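**One-step world.** In a one-step world the starting complex would pass into the isomer of the product along a single curve, but Saturday's run at 2.50 min holds 33.7% complex with one exchanged against 7.5% isomer, so there are two stages, and I solve the late end and the early end apart and join them.

| flask | starting complex | incoming ligand | temperature | remark | time |
|---|---|---|---|---|---|
| Saturday's | 11 mM | 1.05 equiv | −5 °C | run made earlier |  |
| Thursday's | 11 mM | 0.53 equiv | 6 °C | run made earlier |  |
| Monday's | 11 mM | 2.1 equiv | −5 °C | run made earlier |  |
| Tuesday's | 22 mM | 1.05 equiv | 6 °C | run made earlier |  |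
| west | 11 mM | 1.05 equiv | 0 °C | everything together at the start | 20 min |
| south-east | 11 mM | 1.05 equiv (in portions, 4, over 15 min) | 0 °C | first portion at the start, last at 15 min | 20 min |
| south-west | 11 mM (fed, over 15 min) | 1.05 equiv |  | the addition at −40 °C, then warmed to 0 °C; the feed brings no volume worth counting | 20 min |
| north-west | 11 mM | 1.05 equiv (fed, over 15 min) | 0 °C | all else is in the flask from the start; the feed brings no volume worth counting | 20 min |

| run | time / min | isomer of the product / % | complex with one exchanged / % |
|---|---|---|---|
| Saturday's | 2.50 | 7.5 | 33.7 |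
| Saturday's | 8.00 | 26.6 | 35.6 |
| Saturday's | 12.0 | 38.7 | 32.4 |
| Saturday's | 20.0 | 58.3 | 25.2 |
| Thursday's | 3.00 | 19.8 | 17.5 |
| Thursday's | 8.00 | 34.7 | 13.1 |
| Thursday's | 15.0 | 37.1 | 12.4 |
| Thursday's | 25.0 | 41.9 | 10.9 |
| Monday's | 6.00 | 17.2 | 34.8 |
| Monday's | 12.0 | 37.4 | 26.5 |
| Monday's | 20.0 | 53.2 | 20.0 |
| Monday's | 25.0 | 58.5 | 15.9 |
| Tuesday's | 2.00 | 26.1 | 38.1 |
| Tuesday's | 4.00 | 45.2 | 33.6 |
| Tuesday's | 10.0 | 67.6 | 24.2 |
| Tuesday's | 25.0 | 75.5 | 21.1 |

(each reading ± 1 percentage point)



- the flask that comes out highest in amount of isomer of the product, in percent of the starting complex charged, or "all alike" when all lie within 1.5 percentage points (west / south-east / south-west / north-west / all alike)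
- isomer of the product at the end, in percent of the starting complex charged, west
- isomer of the product at the end, in percent of the starting complex charged, south-east
- isomer of the product at the end, in percent of the starting complex charged, south-west
- isomer of the product at the end, in percent of the starting complex charged, north-west

**Late end.** I carry the end ratio, c(isomer) over c(complex with one exchanged) in an old flask, an apparent equilibrium constant: the last readings give 3.84 in Thursday's run and 3.58 in Tuesday's, with different charges, so I take 3.71. Monday's ratio, at −5 °C, is still rising, from 2.66 at 20.0 min to 3.68 at 25.0 min, so it is no end ratio and tells me nothing about 0 °C, where I use the value read at 6 °C as a bare assumption.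

**Early end.** The isomer's early rise over the mean c(complex with one exchanged) gives 0.100 min⁻¹ in Saturday's run and 0.110 min⁻¹ in Monday's, with twice the ligand. Tuesday's rise, corrected for the way back by the end ratio, gives 0.364 min⁻¹ at 6 °C. Between these temperatures I read 0.185 min⁻¹ at 0 °C, a half-life of 3.75 min.

**Two ways.** For west, the assumed ratio applied to the mean of Saturday's and Tuesday's last sums gives 70.9%. Separately, the rates make 20 min at 0 °C worth 10.2 min at 6 °C, where Tuesday reads 67.6%. The two lie 3.3 percentage points apart, so I trust about that. For south-east the last portion has 1.33 half-lives against west's 5.33, and weighting the portions by age gives me 59.6%.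

**The forecast.** It names west as highest, “since it has the longest time at temperature”, with 67% there, 62% in south-east, 27% in south-west and 57% in north-west.

**The result.** The flasks give 71.8% in west, 54.6% in south-east, 27.9% in south-west and 55.8% in north-west, so west leads.

    complex with one exchanged ⇌ isomer of the product (K = 6.50, k = 0.190 min⁻¹, Ea = 77.0 kJ mol⁻¹, ΔH = −65.0 kJ mol⁻¹)
    starting complex + incoming ligand → leaving ligand + complex with one exchanged (k = 82.0 L mol⁻¹ min⁻¹, Ea = 45.0 kJ mol⁻¹)
    complex with one exchanged + incoming ligand ⇌ leaving ligand + complex with two exchanged (K = 2.40, k = 85.0 L mol⁻¹ min⁻¹, Ea = 39.0 kJ mol⁻¹, ΔH = 6.00 kJ mol⁻¹)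
    (constants at 0 °C)

**The ratio again.** At 20.0 min west reads 4.09, but at 200 min it reads 6.50, so the ratio I assumed for 0 °C is no end ratio there. At 20.0 min south-east reads 2.47, and its 54.6% stands below my 59.6% and 7.4 points below the forecast. The neighbouring flask, west with 4.20 equiv of incoming ligand, is as old as west and ends with 10.6% complex with one exchanged, so my assumed ratio gives 39.3% isomer. That flask gives 41.3% isomer, with 48.0% as complex with two exchanged.

The readings are calculated for substances that don't exist, and the scatter is random.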